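**Plan** (lignan numbering: ArA = 4-hydroxy-3-methoxyphenyl on C7, ArB = the prenyloxy ring on C7'; ring A = O–C7–C8–C8'–C9', ring B = O–C7'–C8'–C8–C9)
- Enabling feature: C9 is a bare CH2 held only by the ring B oxygen and C8, and benzylic C7 is bonded to the oxygen that leads to C9'. A formaldehyde carbon sitting on the C7' oxygen and a C9' carboxylate can therefore add together across a C8=C7 styrene.
- Cuts, in retrosynthetic order: prenyl O–C and silyl O–Si; the ring A ether back to a C9' lactone; C8–C9 and C7–O in one step, leading to a cis-5-styryl-6-aryl-1,3-dioxan-4-one; the acetal CH2 (formaldehyde); C7'–C8' (aldol); C8=C7 (Wittig).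
- Forward order: Wittig and aldol reactions join the chain, the dioxanone ring is closed, the key isomerisation closes ring B and then ring A as its lactone, the lactone is taken to the ether through the diol, and ArB is unmasked and prenylated before ArA is freed.
- Stereochemistry: C7' and C8' come from an (R)-4-benzyloxazolidinone syn-aldol; C8 and C7 are set in the key step by the cis-fused lactone and the exo placement of ArA, and no centre is touched afterwards.

Key step: step 8

Assumption: the SMILES is read as the (7R,8S,7'R,8'S) isomer, cis-fused with both aryl groups exo, which calls for the (R)-auxiliary; the Wittig product is carried on as the purified (E)-acid.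

**Step 1**
Reactants: 1 vanillin
Product: 2 3-methoxy-4-(triisopropylsilyloxy)benzaldehyde
Conditions: iPr3SiCl, imidazole, DMF, rt
Reagents that add atoms: triisopropylsilyl chloride, CC(C)[Si](Cl)(C(C)C)C(C)C
Why: Imidazole-promoted silylation of the phenol; the bulky aryl silyl ether keeps ArA electron-rich and should survive amide bases, LiOOH at 0 °C, Me3SiOTf and borohydride.

**Step 2**
Reactants: 2 3-methoxy-4-(triisopropylsilyloxy)benzaldehyde; 3 (2-carboxyethyl)triphenylphosphonium bromide
Product: 5 (E)-4-[3-methoxy-4-(triisopropylsilyloxy)phenyl]but-3-enoic acid, via carboxylate ylide 4 (not isolated)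
Conditions: 3, NaN(SiMe3)2 (2.1 equiv), THF, 0 °C; then 2, −78 °C → rt; 1 M HCl; purification to the (E)-isomer
Reagents that add atoms: none
Why: Wittig reaction of the carboxylate-bearing ylide, which with aromatic aldehydes is expected to give mainly the (E)-β,γ-unsaturated acid, the non-nucleophilic amide base sparing the aryl silyl ether.

**Step 3**
Reactants: 5 (E)-4-[3-methoxy-4-(triisopropylsilyloxy)phenyl]but-3-enoic acid; 6 (R)-4-benzyloxazolidin-2-one
Product: 8 (R)-4-benzyl-3-[(E)-4-(3-methoxy-4-triisopropylsilyloxyphenyl)but-3-enoyl]oxazolidin-2-one, via mixed pivalic anhydride 7 (not isolated)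
Conditions: t-BuCOCl, Et3N, THF, −20 °C; then LiCl, 6, −20 °C → rt
Reagents that add atoms: none
Why: N-acylation of the oxazolidinone through the mixed anhydride under LiCl/Et3N, conditions mild enough that the β,γ-double bond should not move into conjugation.

**Step 4**
Reactants: 1 vanillin
Product: 9 4-formyl-2-methoxyphenyl methanesulfonate
Conditions: MeSO2Cl, Et3N, CH2Cl2, 0 °C
Reagents that add atoms: methanesulfonyl chloride, CS(Cl)(=O)=O
Why: Sulfonylation of the phenol; the mesylate (unlike an aryl carboxylate) is inert to LiOOH, Lewis acid and borohydride, makes ArB a poor donor for the key step, and can later be removed with an amide base.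

**Step 5**
Reactants: 8 (R)-4-benzyl-3-[(E)-4-(3-methoxy-4-triisopropylsilyloxyphenyl)but-3-enoyl]oxazolidin-2-one; 9 4-formyl-2-methoxyphenyl methanesulfonate
Product: 11 (R)-4-benzyl-3-{(2R,3R)-3-hydroxy-3-[3-methoxy-4-(methylsulfonyloxy)phenyl]-2-[(E)-2-(3-methoxy-4-triisopropylsilyloxyphenyl)vinyl]propanoyl}oxazolidin-2-one, via dibutylboron dienolate 10 (not isolated)
Conditions: Bu2BOTf, iPr2NEt, CH2Cl2, −78 → 0 °C; then 9, −78 → 0 °C; pH 7 buffer, MeOH, 30% H2O2, 0 °C
Reagents that add atoms: none
Why: Evans syn-aldol reaction, in which the (Z)-boron dienolate reacts at its α-carbon through a Zimmerman–Traxler chair on the face away from the benzyl group of the (R)-auxiliary, setting C8' (R) and C7' (R) in the syn relationship.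

**Step 6**
Reactants: 11 the syn-aldol imide
Product: 13 (2R,3R)-3-hydroxy-3-[3-methoxy-4-(methylsulfonyloxy)phenyl]-2-[(E)-2-(3-methoxy-4-triisopropylsilyloxyphenyl)vinyl]propanoic acid, via lithium percarboxylate 12 (not isolated)
Conditions: LiOH, 30% H2O2, THF/H2O (3:1), 0 °C; then Na2SO3; 1 M HCl to pH 3
Reagents that add atoms: hydrogen peroxide (reacts as LiOOH and supplies the oxygen of the acid OH), OO
Why: Hydroperoxide hydrolysis of the exocyclic imide carbonyl (standard auxiliary removal) should leave the aryl mesylate, the aryl silyl ether, the styrene and both stereocentres untouched, and sulfite reduces the percarboxylate before acidification.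

**Step 7**
Reactants: 13 the syn-β-hydroxy acid; 14 formaldehyde (monomer from cracked paraformaldehyde)
Product: 16 (5R,6R)-6-[3-methoxy-4-(methylsulfonyloxy)phenyl]-5-[(E)-2-(3-methoxy-4-triisopropylsilyloxyphenyl)vinyl]-1,3-dioxan-4-one, via bis(trimethylsilyl) derivative 15 (not isolated)
Conditions: (Me3Si)2NH, CH2Cl2, rt, evaporate; then CH2O (CH2Cl2 solution), Me3SiOTf (0.1 equiv), CH2Cl2, −78 °C; pyridine quench at −78 °C
Reagents that add atoms: none
Why: Silyl-triflate-catalysed acetalisation of a bis-silylated β-hydroxy acid with an aldehyde, the usual route to 1,3-dioxan-4-ones, run cold and quenched with base so that the new acetal does not ionise further; the C7'–O bond is not broken, so the syn-aldol becomes the 5,6-cis ring.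

**Step 8**
Reactants: 16 the cis-5-styryl-6-aryl-1,3-dioxan-4-one
Product: 19 2-(3-methoxy-4-triisopropylsilyloxyphenyl)-6-[3-methoxy-4-(methylsulfonyloxy)phenyl]-3,7-dioxabicyclo[3.3.0]octan-4-one (cis-fused; both aryl groups exo; 7R,8S,7'R,8'R in lignan numbering), via oxocarbenium silyl ester 17 (not isolated), via benzylic cation 18 (not isolated)
Conditions: Me3SiOTf (1.2 equiv), 2,6-di-tert-butyl-4-methylpyridine (0.3 equiv), CH2Cl2 (0.02 M), −78 → −20 °C; aq. NaHCO3
Reagents that add atoms: none
Why: Proposed new method: Me3SiOTf silylates the carbonyl oxygen of 16, the acetal carbon C9 then loses the silyl carboxylate and not the alkoxy oxygen, and the resulting O-methylene oxocarbenium ion 17 bonds through C9 to the styrene carbon C8, leaving the p-silyloxybenzyl cation 18 at C7 that the silyl carboxylate captures with return of Me3SiOTf, so that 16 is simply isomerised to 19. The closest known reaction types are the Lewis-acid opening of 1,3-dioxan-4-ones to oxocarbenium ions (the first stage of Petasis–Ferrier-type rearrangements) and Prins cyclisations of (E)-styrenyl homoallylic ethers that stop at a trapped benzylic cation; their union in one isomerisation is what is new. Ring B closes 5-exo with respect to the alkene (the C9=O+ bond lies inside the new ring), and ring A closes as the γ-lactone by 5-exo attack of the carboxylate oxygen on the C7 cation. C8 is set cis to the C8' carboxyl group because only that cation can lactonise (a trans-fused bicyclo[3.3.0] lactone is out of reach, and the trans cation can fragment back to 17), while C7 is set with ArA exo by anti addition of C9 and the carboxylate oxygen across the (E)-alkene, backed by reversible ionisation of the benzylic acyloxy bond toward the convex-face aryl isomer; C7' and C8' are carried over unchanged from the syn-aldol. The step needs attack at C8 and not at C7 (bonding to C7 would open a 2-oxonia-Cope scrambling path), no ionisation at C7' and no arylation of the cation: the p-silyloxy group of ArA polarises the styrene toward a C7 cation, the mesylate makes ArB a poor donor and a poor Friedel–Crafts partner and destabilises the aryl-conjugated oxocarbenium ion that a [3,3] shift would give, and the hindered pyridine removes adventitious acid that would otherwise protonate the styrene.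

**Step 9**
Reactants: 19 the furofuranone
Product: 20 2-[3-methoxy-4-(methylsulfonyloxy)phenyl]-3-(hydroxymethyl)-4-[hydroxy(3-methoxy-4-triisopropylsilyloxyphenyl)methyl]tetrahydrofuran (2,3-trans-3,4-cis; 7R,8S,7'R,8'S in lignan numbering)
Conditions: LiBH4, THF, 0 °C → rt; H2O work-up
Reagents that add atoms: none
Why: Borohydride reduction of a γ-lactone to the 1,4-diol; LiBH4 should not attack the aryl sulfonate or the silyl ether, and C7 keeps its configuration because only the acyl C–O bond is cleaved.

**Step 10**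
Reactants: 20 the diol
Product: 22 2-(3-methoxy-4-triisopropylsilyloxyphenyl)-6-[3-methoxy-4-(methylsulfonyloxy)phenyl]-3,7-dioxabicyclo[3.3.0]octane (7R,8S,7'R,8'S; both aryl groups exo), via primary mesylate 21 (not isolated)
Conditions: MeSO2Cl (1.1 equiv), pyridine, CH2Cl2, 0 °C → rt
Reagents that add atoms: none
Why: Selective sulfonylation of the primary C9' hydroxyl followed by 5-exo-tet displacement by the C7 hydroxyl (intramolecular Williamson etherification, the usual closure of furofuran lignan diols), so that the C7–O bond is kept and ArA stays exo under non-acidic conditions.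

**Step 11**
Reactants: 22 the furofuran aryl mesylate
Product: 23 2-(3-methoxy-4-triisopropylsilyloxyphenyl)-6-(4-hydroxy-3-methoxyphenyl)-3,7-dioxabicyclo[3.3.0]octane (7R,8S,7'R,8'S)
Conditions: LiN(iPr)2 (3 equiv), THF, −78 → 0 °C; aq. NH4Cl
Reagents that add atoms: none
Why: Amide-base cleavage of an aryl methanesulfonate (deprotonation of the S-methyl group and loss of sulfene release the phenoxide); the furofuran has no comparably acidic proton and the hindered silyl ether is inert.

**Step 12**
Reactants: 23 the ArB phenol; 24 1-bromo-3-methylbut-2-ene (prenyl bromide)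
Product: 25 2-(3-methoxy-4-triisopropylsilyloxyphenyl)-6-[3-methoxy-4-(3-methylbut-2-enyloxy)phenyl]-3,7-dioxabicyclo[3.3.0]octane (7R,8S,7'R,8'S)
Conditions: K2CO3, acetone, 40 °C
Reagents that add atoms: none
Why: Williamson O-alkylation of the only free phenol with a reactive allylic bromide under mild carbonate conditions that should not disturb the silyl ether.

**Step 13**
Reactants: 25 the silyl-protected prenyl ether
Product: 26 CNP0185952.2, 2-(4-hydroxy-3-methoxyphenyl)-6-[3-methoxy-4-(3-methylbut-2-enyloxy)phenyl]-3,7-dioxabicyclo[3.3.0]octane (7R,8S,7'R,8'S)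
Conditions: Bu4NF, AcOH (1:1), THF, 0 °C → rt
Reagents that add atoms: none
Why: Fluoride cleavage of the aryl silyl ether, buffered with AcOH so that the p-hydroxybenzylic ether cannot open through a quinone methide; the prenyl ether and all four stereocentres are unaffected.

**Compound list**
1 | vanillin (4-hydroxy-3-methoxybenzaldehyde) | COc1cc(C=O)ccc1O | starting material
2 | 3-methoxy-4-(triisopropylsilyloxy)benzaldehyde | COc1cc(C=O)ccc1O[Si](C(C)C)(C(C)C)C(C)C | intermediate
3 | (2-carboxyethyl)triphenylphosphonium bromide | [Br-].OC(=O)CC[P+](c1ccccc1)(c1ccccc1)c1ccccc1 | starting material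
4 | sodium 3-(triphenylphosphoranylidene)propanoate (carboxylate ylide) | [Na+].[O-]C(=O)CC=P(c1ccccc1)(c1ccccc1)c1ccccc1 | intermediate
5 | (E)-4-[3-methoxy-4-(triisopropylsilyloxy)phenyl]but-3-enoic acid | OC(=O)C/C=C/c1ccc(O[Si](C(C)C)(C(C)C)C(C)C)c(OC)c1 | intermediate
6 | (R)-4-benzyloxazolidin-2-one | O=C1N[C@H](Cc2ccccc2)CO1 | starting material
7 | mixed anhydride of 5 with pivalic acid | CC(C)(C)C(=O)OC(=O)C/C=C/c1ccc(O[Si](C(C)C)(C(C)C)C(C)C)c(OC)c1 | intermediate
8 | (R)-4-benzyl-3-[(E)-4-(3-methoxy-4-triisopropylsilyloxyphenyl)but-3-enoyl]oxazolidin-2-one | O=C(C/C=C/c1ccc(O[Si](C(C)C)(C(C)C)C(C)C)c(OC)c1)N1[C@H](Cc2ccccc2)COC1=O | intermediate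
9 | 4-formyl-2-methoxyphenyl methanesulfonate | COc1cc(C=O)ccc1OS(C)(=O)=O | intermediate
10 | (Z)-dibutylboron dienolate of 8 | CCCCB(CCCC)O/C(=C\C=C\c1ccc(O[Si](C(C)C)(C(C)C)C(C)C)c(OC)c1)N1[C@H](Cc2ccccc2)COC1=O | intermediate
11 | (R)-4-benzyl-3-{(2R,3R)-3-hydroxy-3-[3-methoxy-4-(methylsulfonyloxy)phenyl]-2-[(E)-2-(3-methoxy-4-triisopropylsilyloxyphenyl)vinyl]propanoyl}oxazolidin-2-one (syn-aldol adduct) | O=C(N1[C@H](Cc2ccccc2)COC1=O)[C@H](/C=C/c1ccc(O[Si](C(C)C)(C(C)C)C(C)C)c(OC)c1)[C@@H](O)c1ccc(OS(C)(=O)=O)c(OC)c1 | intermediate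
12 | lithium percarboxylate corresponding to acid 13 | [Li+].[O-]OC(=O)[C@H](/C=C/c1ccc(O[Si](C(C)C)(C(C)C)C(C)C)c(OC)c1)[C@@H](O)c1ccc(OS(C)(=O)=O)c(OC)c1 | intermediate
13 | (2R,3R)-3-hydroxy-3-[3-methoxy-4-(methylsulfonyloxy)phenyl]-2-[(E)-2-(3-methoxy-4-triisopropylsilyloxyphenyl)vinyl]propanoic acid | OC(=O)[C@H](/C=C/c1ccc(O[Si](C(C)C)(C(C)C)C(C)C)c(OC)c1)[C@@H](O)c1ccc(OS(C)(=O)=O)c(OC)c1 | intermediate
14 | formaldehyde (monomer, from paraformaldehyde) | C=O | starting material
15 | trimethylsilyl ester and trimethylsilyl ether of 13 | C[Si](C)(C)OC(=O)[C@H](/C=C/c1ccc(O[Si](C(C)C)(C(C)C)C(C)C)c(OC)c1)[C@@H](O[Si](C)(C)C)c1ccc(OS(C)(=O)=O)c(OC)c1 | intermediate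
16 | (5R,6R)-6-[3-methoxy-4-(methylsulfonyloxy)phenyl]-5-[(E)-2-(3-methoxy-4-triisopropylsilyloxyphenyl)vinyl]-1,3-dioxan-4-one (5,6-cis) | O=C1OCO[C@@H](c2ccc(OS(C)(=O)=O)c(OC)c2)[C@H]1/C=C/c1ccc(O[Si](C(C)C)(C(C)C)C(C)C)c(OC)c1 | intermediate
17 | O-methylene oxocarbenium ion on the C7' oxygen, C9' as trimethylsilyl ester (triflate salt) | C=[O+][C@@H](c1ccc(OS(C)(=O)=O)c(OC)c1)[C@H](C(=O)O[Si](C)(C)C)/C=C/c1ccc(O[Si](C(C)C)(C(C)C)C(C)C)c(OC)c1.[O-]S(=O)(=O)C(F)(F)F | intermediate
18 | ring B tetrahydrofuran carrying the C7 benzylic cation cis to the trimethylsilyl ester (triflate salt) | COc1cc(ccc1O[Si](C(C)C)(C(C)C)C(C)C)[CH+][C@@H]1CO[C@@H](c2ccc(OS(C)(=O)=O)c(OC)c2)[C@@H]1C(=O)O[Si](C)(C)C.[O-]S(=O)(=O)C(F)(F)F | intermediate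
19 | 2-(3-methoxy-4-triisopropylsilyloxyphenyl)-6-[3-methoxy-4-(methylsulfonyloxy)phenyl]-3,7-dioxabicyclo[3.3.0]octan-4-one (7R,8S,7'R,8'R; cis-fused, aryl groups exo) | COc1cc(ccc1O[Si](C(C)C)(C(C)C)C(C)C)[C@@H]2OC(=O)[C@@H]3[C@H]2CO[C@H]3c2ccc(OS(C)(=O)=O)c(OC)c2 | intermediate
20 | 2-[3-methoxy-4-(methylsulfonyloxy)phenyl]-3-(hydroxymethyl)-4-[hydroxy(3-methoxy-4-triisopropylsilyloxyphenyl)methyl]tetrahydrofuran (7R,8S,7'R,8'S) | COc1cc(ccc1O[Si](C(C)C)(C(C)C)C(C)C)[C@H](O)[C@@H]1CO[C@@H](c2ccc(OS(C)(=O)=O)c(OC)c2)[C@@H]1CO | intermediate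
21 | C9' methanesulfonate of diol 20 | COc1cc(ccc1O[Si](C(C)C)(C(C)C)C(C)C)[C@H](O)[C@@H]1CO[C@@H](c2ccc(OS(C)(=O)=O)c(OC)c2)[C@@H]1COS(C)(=O)=O | intermediate
22 | 2-(3-methoxy-4-triisopropylsilyloxyphenyl)-6-[3-methoxy-4-(methylsulfonyloxy)phenyl]-3,7-dioxabicyclo[3.3.0]octane (7R,8S,7'R,8'S) | COc1cc(ccc1O[Si](C(C)C)(C(C)C)C(C)C)[C@@H]2OC[C@@H]3[C@H]2CO[C@H]3c2ccc(OS(C)(=O)=O)c(OC)c2 | intermediate
23 | 2-(3-methoxy-4-triisopropylsilyloxyphenyl)-6-(4-hydroxy-3-methoxyphenyl)-3,7-dioxabicyclo[3.3.0]octane (7R,8S,7'R,8'S) | COc1cc(ccc1O[Si](C(C)C)(C(C)C)C(C)C)[C@@H]2OC[C@@H]3[C@H]2CO[C@H]3c2ccc(O)c(OC)c2 | intermediate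
24 | 1-bromo-3-methylbut-2-ene (prenyl bromide) | CC(C)=CCBr | starting material
25 | 2-(3-methoxy-4-triisopropylsilyloxyphenyl)-6-[3-methoxy-4-(3-methylbut-2-enyloxy)phenyl]-3,7-dioxabicyclo[3.3.0]octane (7R,8S,7'R,8'S) | COc1cc(ccc1O[Si](C(C)C)(C(C)C)C(C)C)[C@@H]2OC[C@@H]3[C@H]2CO[C@H]3c2ccc(OCC=C(C)C)c(OC)c2 | intermediate
26 | CNP0185952.2, 2-(4-hydroxy-3-methoxyphenyl)-6-[3-methoxy-4-(3-methylbut-2-enyloxy)phenyl]-3,7-dioxabicyclo[3.3.0]octane (7R,8S,7'R,8'S) | COc1cc([C@@H]2OC[C@@H]3[C@H]2CO[C@H]3c2ccc(OCC=C(C)C)c(OC)c2)ccc1O | target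

Total step count: 13.
Longest linear sequence: 12 steps (steps 1–3 and 5–13, from vanillin to 26); step 4 is the one-step side branch.

**Steps most likely to fail**

Step 8 (key step). The silylated dioxanone may simply re-close instead of cyclising. The oxocarbenium ion may bond to C7 and scramble by a [3,3] shift. The cation with C7 trans to the carboxyl group may be drained by elimination or arylation before it can revert.

Step 7. The freshly formed acyloxy acetal may ionise prematurely under the silyl triflate, the formaldehyde may polymerise faster than it is captured, or adventitious acid may lactonise the styryl acid. The fallback brings in C9 as an electrophile under buffered conditions and sets out from 13. Chloromethyl chlorosulfate with NaHCO3 and Bu4NHSO4 in CH2Cl2/H2O should give the chloromethyl ester F1. Ag2O with 4 Å sieves in CH2Cl2 would then close the acetal by 6-exo O-alkylation of the C7' hydroxyl (silver-assisted alkylation of an alcohol by an acyloxymethyl halide), which comes back to the route at 16.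

Step 5. The styryl-substituted dienolate may react through its γ-carbon, lose alkene geometry, or show weak facial control. The fallback attaches ArA after the aldol and sets out from 6, using 9 and 2 from the route. Acylation of 6 with but-3-enoic acid (t-BuCOCl, Et3N, LiCl) gives (R)-4-benzyl-3-(but-3-enoyl)oxazolidin-2-one F2. Its dibutylboron enolate with 9, under the conditions of step 5, should give the α-vinyl syn-aldol adduct F3. Cross-metathesis of F3 with 3-methoxy-4-(triisopropylsilyloxy)styrene F4 (from 2 and Ph3P=CH2), using the second-generation Grubbs catalyst in CH2Cl2 at 40 °C, would install the (E)-styrene and come back to the route at 11.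

**Further compounds**
F1 | step 7 | chloromethyl ester of 13 | ClCOC(=O)[C@H](/C=C/c1ccc(O[Si](C(C)C)(C(C)C)C(C)C)c(OC)c1)[C@@H](O)c1ccc(OS(C)(=O)=O)c(OC)c1
F2 | step 5 | (R)-4-benzyl-3-(but-3-enoyl)oxazolidin-2-one | C=CCC(=O)N1[C@H](Cc2ccccc2)COC1=O
F3 | step 5 | (R)-4-benzyl-3-{(2R,3R)-3-hydroxy-3-[3-methoxy-4-(methylsulfonyloxy)phenyl]-2-vinylpropanoyl}oxazolidin-2-one | O=C(N1[C@H](Cc2ccccc2)COC1=O)[C@H](C=C)[C@@H](O)c1ccc(OS(C)(=O)=O)c(OC)c1
F4 | step 5 | 3-methoxy-4-(triisopropylsilyloxy)styrene | C=Cc1ccc(O[Si](C(C)C)(C(C)C)C(C)C)c(OC)c1
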